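The reading at 8.0 min set my first question: how much reagent had crossed into the reaction phase by then? The four flasks differ in the charge of reagent in the second phase.

    reagent in the reaction phase ⇌ reagent in the second phase, rate k1*([reagent in the reaction phase] - [reagent in the second phase]/K1) per volume of the first phase (K1 = 0.54, k1 = 0.0019 /s)
    starting material + reagent in the reaction phase → target (k2 = 3.7 /M/s)
    reagent in the reaction phase + target → over-reacted product (k3 = 0.45 /M/s)
    reagent in the reaction phase + protic impurity → quenched reagent (k4 = 9.4 /M/s)

| flask | starting material | reagent in the second phase | protic impurity | time | volume of the second phase over the first |
|---|---|---|---|---|---|
| Wednesday's | 0.020 M | 0.00800 M | 0.400 mM | 8.0 min | 2.0 |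
| Tuesday's | 0.020 M | 0.0150 M | 0.400 mM | 8.0 min | 2.0 |
| Saturday's | 0.020 M | 0.0300 M | 0.400 mM | 8.0 min | 2.0 |
| Sunday's | 0.020 M | 0.0600 M | 0.400 mM | 8.0 min | 2.0 |

- in the second phase: reagent in the second phase; everything else is in the first
- charges count per volume of the first phase; a concentration in a rate is the amount of a species over the volume of its own phase; every rate counts per litre of the first phase
- "hardly changes" means that all values lie within two and a half points (for a concentration: within two and a half percent of the largest)
- run time (Wednesday's): 8.0 min

1. [target] at the end for Wednesday's, Tuesday's, Saturday's, Sunday's, in this order
2. the course of these numbers from the first flask to the last (falls all the way / falls, then rises / rises, then falls / hardly changes / rises all the way)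

While [reagent in the reaction phase] stayed small, I could drop the return term of step one. The charge counts per litre of the first phase, and its concentration in its own phase is that charge over 2.0. The stock therefore decays first-order, and integrating gives a constant of 0.106 /min, the transfer coefficient over the partition ratio and the volume ratio. Over 8.0 min the exponent is 0.848, so one minus its exponential comes to 57.0%: this is the released fraction, the part of a charge that has crossed by the reading.

Next I asked whether the crossing reagent stayed small. At the charged [starting material] its half-life by step two is 0.156 min, much shorter than the 9.47 min time constant of the leak, so the transfer is the rate-limiting step. At the start, the protic impurity takes about 5.08% of what crosses, relative to step two.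

That made the released amount a ceiling on target, and I then asked where it meets the starting material. It is 0.00456 M for Wednesday's, 0.00855 M for Tuesday's and 0.0171 M for Saturday's, less than the 0.020 M of starting material. For Sunday's it is 0.0342 M, more than that charge, which makes starting material the limiting reagent there, with a surplus free to attack target by step three. I expected a rise and then a fall, but had no number for the last flask.

The forecast gave 0.004 M, 0.0071 M, 0.0128 M and 0.0112 M, with the course rises, then falls, holding that “the row peaks near the third flask and drops at the last”.

The flasks gave 0.00409 M, 0.00741 M, 0.0130 M and 0.0126 M, and the course rises, then falls.

The second phase was the clock to read. On Wednesday's it held 44.0% of its charge at 8.00 min, against 43.0% from the released fraction, and target stood under its ceiling of 0.00456 M. On Sunday's, where the fraction reckoned 1.71 times the charge of starting material across, starting material was down to 0.852% at the reading and over-reacted product stood at 36.3%. The resistance to the transfer and the hour of the reading acted together on Wednesday's flask: it held 0.00409 M of target at the reading, against 0.00727 M with the resistance taken away and 0.00727 M at a reading ten times later.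

The numbers of this flask were set for the occasion; the result is computed.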